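**Retrosynthetic overview**
1. The last step cleaves two benzyl ethers from the fully assembled, protected isocoumarin 13.
2. The pyranone ring is the only ring built: carboxylate-directed C–H activation/annulation of diaryl ether benzoic acid 9 with the hexanoyl-derived sulfoxonium ylide 11 forms C4–C4a and O2–C3.
3. The diaryl ether C–O bond comes from Ullmann coupling of the hindered phenol 7 with 4-(benzyloxy)-2-bromobenzoic acid 8.
4. Phenol 7 comes from olivetol 1 by Vilsmeier formylation, 4-O-methylation, 2-O-benzylation and Baeyer–Villiger oxidation; the formyl carbon marks where the ether oxygen ends up.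
5. Ring order: both benzene rings are bought; the lactone ring is closed in the penultimate step.

Assumption: the target has no stereocentre and no stereogenic double bond, so the achiral compound itself is the "single enantiomer"; 4-(benzyloxy)-2-bromobenzoic acid is taken as a catalogue building block.

**Route**

Step 1
Reactants: 1 olivetol (5-pentylbenzene-1,3-diol)
Product: 3 2,4-dihydroxy-6-pentylbenzaldehyde, via iminium chloride 2 (not isolated)
Conditions: POCl3, DMF, 0 °C to rt; then H2O, 50 °C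
Reagents that add atoms: N,N-dimethylformamide CN(C)C=O (formyl carbon); water O (aldehyde oxygen); POCl3 O=P(Cl)(Cl)Cl (chloride counter-ion of 2 only)
Why: Vilsmeier–Haack formylation of the resorcinol goes ortho to one OH and para to the other, next to the pentyl chain, and the iminium salt hydrolyses to the aldehyde.

Step 2
Reactants: 3 2,4-dihydroxy-6-pentylbenzaldehyde
Product: 4 2-hydroxy-4-methoxy-6-pentylbenzaldehyde
Conditions: MeI (1.1 equiv), K2CO3 (1.1 equiv), acetone, rt
Reagents that add atoms: iodomethane CI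
Why: Williamson etherification is selective for the 4-OH, which is more acidic and not locked in the hydrogen bond to the aldehyde as the 2-OH is.

Step 3
Reactants: 4 2-hydroxy-4-methoxy-6-pentylbenzaldehyde
Product: 5 2-(benzyloxy)-4-methoxy-6-pentylbenzaldehyde
Conditions: BnBr, K2CO3, DMF, 60 °C
Reagents that add atoms: benzyl bromide BrCc1ccccc1
Why: Williamson benzylation of the remaining chelated phenol under more forcing conditions installs a group that is removed at the end without touching the methyl ether.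

Step 4
Reactants: 5 2-(benzyloxy)-4-methoxy-6-pentylbenzaldehyde
Product: 7 2-(benzyloxy)-4-methoxy-6-pentylphenol, via aryl formate 6 (not isolated)
Conditions: mCPBA, CH2Cl2, 0 °C to rt; then K2CO3 (cat.), MeOH, rt
Reagents that add atoms: mCPBA OOC(=O)c1cccc(Cl)c1
Why: In this Baeyer–Villiger (Dakin-type) oxidation the electron-rich 2,4-dialkoxyaryl group migrates to give the formate, which methanolysis cleaves to the phenol.

Step 5
Reactants: 7 2-(benzyloxy)-4-methoxy-6-pentylphenol; 8 4-(benzyloxy)-2-bromobenzoic acid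
Product: 9 4-(benzyloxy)-2-[2-(benzyloxy)-4-methoxy-6-pentylphenoxy]benzoic acid
Conditions: CuI (10 mol %), 2,2,6,6-tetramethylheptane-3,5-dione (20 mol %), Cs2CO3 (3 equiv), NMP, 110 °C, Ar; then 1 M HCl
Reagents that add atoms: none
Why: In this Ullmann diaryl ether synthesis the ortho-carboxylate binds copper and accelerates displacement of the bromide, which lets the di-ortho-substituted, electron-rich phenoxide couple.

Step 6
Reactants: 10 hexanoyl chloride
Product: 11 1-[dimethyl(oxo)-λ6-sulfanylidene]heptan-2-one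
Conditions: Me3S(O)I (3 equiv), KOtBu (3 equiv), THF, reflux; then 10, 0 °C to rt
Reagents that add atoms: trimethylsulfoxonium iodide C[S+](C)(C)=O.[I-]
Why: C-acylation of the Corey–Chaykovsky ylide (dimethylsulfoxonium methylide) gives the stabilised β-keto sulfoxonium ylide, a second equivalent of methylide acting as base.

Step 7
Reactants: 9 4-(benzyloxy)-2-[2-(benzyloxy)-4-methoxy-6-pentylphenoxy]benzoic acid; 11 1-[dimethyl(oxo)-λ6-sulfanylidene]heptan-2-one
Product: 13 6-(benzyloxy)-8-[2-(benzyloxy)-4-methoxy-6-pentylphenoxy]-3-pentyl-1H-isochromen-1-one, via keto acid 12 (not isolated)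
Conditions: [Cp*RhCl2]2 (4 mol %), AgSbF6 (16 mol %), NaOAc (0.5 equiv), CF3CH2OH, 80 °C, Ar
Reagents that add atoms: none
Why: Carboxylate-directed C–H activation by the cationic Cp*Rh catalyst (trivalent rhodium) at the only free ortho position, carbene insertion from the sulfoxonium ylide and cyclodehydration (enol lactonisation) give the 3-pentyl isocoumarin as a single regioisomer.

Step 8
Reactants: 13 6-(benzyloxy)-8-[2-(benzyloxy)-4-methoxy-6-pentylphenoxy]-3-pentyl-1H-isochromen-1-one
Product: 14 6-hydroxy-8-(2-hydroxy-4-methoxy-6-pentylphenoxy)-3-pentyl-1H-isochromen-1-one (CNP0409817.0)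
Conditions: BCl3 (5 equiv), C6HMe5 (6 equiv), CH2Cl2, −78 °C; then aq. NaHCO3
Reagents that add atoms: none
Why: Lewis-acid debenzylation with pentamethylbenzene as benzyl-cation scavenger cleaves both benzyl ethers at low temperature and spares the non-chelated methyl ether, the diaryl ether and the enol-lactone double bond.

**Compound list**
1 | olivetol (5-pentylbenzene-1,3-diol) | CCCCCc1cc(O)cc(O)c1 | starting material
2 | [(2,4-dihydroxy-6-pentylphenyl)methylidene]dimethyliminium chloride | CCCCCc1cc(O)cc(O)c1C=[N+](C)C.[Cl-] | intermediate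
3 | 2,4-dihydroxy-6-pentylbenzaldehyde | CCCCCc1cc(O)cc(O)c1C=O | intermediate
4 | 2-hydroxy-4-methoxy-6-pentylbenzaldehyde | CCCCCc1cc(OC)cc(O)c1C=O | intermediate
5 | 2-(benzyloxy)-4-methoxy-6-pentylbenzaldehyde | CCCCCc1cc(OC)cc(OCc2ccccc2)c1C=O | intermediate
6 | 2-(benzyloxy)-4-methoxy-6-pentylphenyl formate | CCCCCc1cc(OC)cc(OCc2ccccc2)c1OC=O | intermediate
7 | 2-(benzyloxy)-4-methoxy-6-pentylphenol | CCCCCc1cc(OC)cc(OCc2ccccc2)c1O | intermediate
8 | 4-(benzyloxy)-2-bromobenzoic acid | OC(=O)c1ccc(OCc2ccccc2)cc1Br | starting material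
9 | 4-(benzyloxy)-2-[2-(benzyloxy)-4-methoxy-6-pentylphenoxy]benzoic acid | CCCCCc1cc(OC)cc(OCc2ccccc2)c1Oc1cc(OCc2ccccc2)ccc1C(O)=O | intermediate
10 | hexanoyl chloride | CCCCCC(Cl)=O | starting material
11 | 1-[dimethyl(oxo)-λ6-sulfanylidene]heptan-2-one | CCCCCC(=O)C=S(C)(C)=O | intermediate
12 | 4-(benzyloxy)-2-[2-(benzyloxy)-4-methoxy-6-pentylphenoxy]-6-(2-oxoheptyl)benzoic acid | CCCCCC(=O)Cc1cc(OCc2ccccc2)cc(Oc2c(CCCCC)cc(OC)cc2OCc2ccccc2)c1C(O)=O | intermediate
13 | 6-(benzyloxy)-8-[2-(benzyloxy)-4-methoxy-6-pentylphenoxy]-3-pentyl-1H-isochromen-1-one | CCCCCc1cc2cc(OCc3ccccc3)cc(Oc3c(OCc4ccccc4)cc(OC)cc3CCCCC)c2c(=O)o1 | intermediate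
14 | 6-hydroxy-8-(2-hydroxy-4-methoxy-6-pentylphenoxy)-3-pentyl-1H-isochromen-1-one | CCCCCc1cc2cc(O)cc(Oc3c(O)cc(OC)cc3CCCCC)c2c(=O)o1 | target

**Totals**
Total step count: 8. Longest linear sequence: 7 steps (steps 1, 2, 3, 4, 5, 7, 8 from olivetol); step 6 is a one-step side branch.

**Three steps most likely to fail**

Step 5 (Ullmann coupling of a di-ortho-substituted, oxidation-prone phenol). The fallback sets out from 7 and comes back at 9, replacing copper catalysis with SNAr and an oxidation. Phenol 7 and purchased 4-(benzyloxy)-2-fluorobenzaldehyde (O=Cc1ccc(OCc2ccccc2)cc1F) with K2CO3 in DMF at 110 °C give 4-(benzyloxy)-2-[2-(benzyloxy)-4-methoxy-6-pentylphenoxy]benzaldehyde F1, the ortho-formyl group activating the fluoride. Pinnick oxidation of F1 (NaClO2, NaH2PO4, 2-methylbut-2-ene, tBuOH/H2O, rt) gives acid 9.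

Step 7 (C–H annulation on an electron-rich, bulky acid). The fallback sets out from 7 and comes back at 13 by the classical lateral-lithiation route to 3-alkylisocoumarins. Purchased methyl orsellinate (COC(=O)c1c(C)cc(O)cc1O) is benzylated at the non-chelated 4-OH (BnBr, K2CO3, acetone) to methyl 4-(benzyloxy)-2-hydroxy-6-methylbenzoate F2. Triflation (Tf2O, pyridine, CH2Cl2, 0 °C) gives methyl 4-(benzyloxy)-2-methyl-6-{[(trifluoromethyl)sulfonyl]oxy}benzoate F3. Palladium-catalysed C–O coupling of F3 with 7 (Pd(OAc)2, 2-di-tert-butylphosphino-2′,4′,6′-triisopropylbiphenyl, K3PO4, toluene, 100 °C) gives methyl 4-(benzyloxy)-2-[2-(benzyloxy)-4-methoxy-6-pentylphenoxy]-6-methylbenzoate F4. Benzylic deprotonation with LiN(iPr)2 (THF, −78 °C) and acylation with N-methoxy-N-methylhexanamide (CCCCCC(=O)N(C)OC) gives methyl 4-(benzyloxy)-2-[2-(benzyloxy)-4-methoxy-6-pentylphenoxy]-6-(2-oxoheptyl)benzoate F5. Acid-catalysed enol lactonisation of F5 with loss of methanol (TsOH·H2O, toluene, 110 °C) gives 13.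

Step 8 (global debenzylation; risk of partial methyl ether cleavage or incomplete removal of the hindered benzyl group). The fallback sets out from 9 and comes back at 14 by deprotecting before the pyranone double bond exists, so plain hydrogenolysis can be used. Hydrogenolysis of 9 (H2, Pd/C, EtOAc/MeOH, rt) gives 4-hydroxy-2-(2-hydroxy-4-methoxy-6-pentylphenoxy)benzoic acid F6. The annulation of step 7 applied to F6 and ylide 11 then gives 14 directly, passing through 4-hydroxy-2-(2-hydroxy-4-methoxy-6-pentylphenoxy)-6-(2-oxoheptyl)benzoic acid F7, which cyclises in the flask.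

Further compounds
F1 | step 5 | 4-(benzyloxy)-2-[2-(benzyloxy)-4-methoxy-6-pentylphenoxy]benzaldehyde | CCCCCc1cc(OC)cc(OCc2ccccc2)c1Oc1cc(OCc2ccccc2)ccc1C=O
F2 | step 7 | methyl 4-(benzyloxy)-2-hydroxy-6-methylbenzoate | COC(=O)c1c(C)cc(OCc2ccccc2)cc1O
F3 | step 7 | methyl 4-(benzyloxy)-2-methyl-6-{[(trifluoromethyl)sulfonyl]oxy}benzoate | COC(=O)c1c(C)cc(OCc2ccccc2)cc1OS(=O)(=O)C(F)(F)F
F4 | step 7 | methyl 4-(benzyloxy)-2-[2-(benzyloxy)-4-methoxy-6-pentylphenoxy]-6-methylbenzoate | CCCCCc1cc(OC)cc(OCc2ccccc2)c1Oc1cc(OCc2ccccc2)cc(C)c1C(=O)OC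
F5 | step 7 | methyl 4-(benzyloxy)-2-[2-(benzyloxy)-4-methoxy-6-pentylphenoxy]-6-(2-oxoheptyl)benzoate | CCCCCC(=O)Cc1cc(OCc2ccccc2)cc(Oc2c(CCCCC)cc(OC)cc2OCc2ccccc2)c1C(=O)OC
F6 | step 8 | 4-hydroxy-2-(2-hydroxy-4-methoxy-6-pentylphenoxy)benzoic acid | CCCCCc1cc(OC)cc(O)c1Oc1cc(O)ccc1C(O)=O
F7 | step 8 | 4-hydroxy-2-(2-hydroxy-4-methoxy-6-pentylphenoxy)-6-(2-oxoheptyl)benzoic acid | CCCCCC(=O)Cc1cc(O)cc(Oc2c(CCCCC)cc(OC)cc2O)c1C(O)=O
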